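(The runs are calculated with constants of no real substance; the scatter is artificial.)

- Count the rate per unit of J: if each unit works on its own, the north run, holding 0.520 of the J of the west run, makes G at that same fraction of the west rate. I take this proportional case, a power of one, as the zero of my scale.

| flask | E | Q | J | time |
|---|---|---|---|---|
| west | 0.250 M | 0.250 M | 0.0250 M |  |
| south-east | 0.150 M | 0.150 M | 0.0250 M |  |
| north | 0.250 M | 0.250 M | 0.0130 M |  |
| south-west | 0.250 M | 0.0500 M | 0.0250 M | 4.8 min |

| west run: time / min | west run: [G] / M | south-east run: time / min | south-east run: [G] / M | north run: time / min | north run: [G] / M |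
|---|---|---|---|---|---|
| 0.21 | 0.0014 | 0.21 | 3 × 10⁻⁴ | 0.21 | 0 |
| 0.65 | 0.0114 | 0.65 | 0.0074 | 0.65 | 0.0049 |
| 1.2 | 0.0278 | 1.2 | 0.0189 | 1.2 | 0.0152 |
| 2.0 | 0.0502 | 2.0 | 0.0352 | 2.0 | 0.0276 |
| 2.8 | 0.0715 | 2.8 | 0.0514 | 2.8 | 0.0393 |
| 3.8 | 0.0995 | 3.8 | 0.0705 | 3.8 | 0.0532 |
| 4.8 | 0.1209 | 4.8 | 0.0847 | 4.8 | 0.0693 |

(each reading ± 8 × 10⁻⁴ M)

* the power of [J] that the first rate follows, about the charge of the west run; measure it at two percent of E made into G
* the south-east run starts with 0.100 M less of E and of Q than the west run, and with no G. Compared where both hold the same amount of E, once fifteen percent of what the south-east run was charged with has turned into G, is the south-east run faster, slower or alike (within a tenth)?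
* G in the south-west run at 4.8 min, as a share of the E charged

- Overall: E + Q -> G, with J as catalyst.
- Constant volume, constant temperature.
- The analysis sees a species whether free or bound.
- An order is taken over about fifteen percent of the charge, up and down.

- My first way compares slopes. Between 0.65 min and 1.2 min the west run gains 6.56% of its E and the north run 4.12%, a ratio of 1.59 where the proportional case asks 1.92. That makes a power of 0.711. The north gain carries a scatter of 11.0%, however, which puts 0.168 on that power.

- My second way compares times at an equal fraction of the charge. The west run holds 11.1% of its E as G at 1.2 min, and the north run holds 11.0% at 2.0 min. Read as a rate ratio, the time ratio 1.67 gives a power of 0.781. But elapsed time is an inverse rate on a straight curve from zero, and the west curve is not one: it turns an average of 0.0267 min⁻¹ of its E up to 0.21 min, slower than the 0.119 min⁻¹ between 0.65 min and 1.2 min. The time ratio counts that slow opening as well, so it is no rate ratio.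

- The two powers lie 0.0700 apart, less than the scatter of the slope, but that nearness is no check, since the second number is not a rate order. I keep the slope and commit to 0.711 as the J-power, the apparent reaction order in J: the logarithm of the west-over-north ratio of gains over one early stretch of time, divided by the logarithm of the west-over-north ratio of J.

- The forecast gives 0.9 for the power, alike for the south-east comparison and 14% for the south-west run. On the power it stands 0.189 above mine, working from near-steady rates: “Across a 1.9-fold change in J, this gives an order of about 0.9”.

    J + E → JE (27.36 M⁻¹ min⁻¹)
    JE + Q → Vy (24.12 M⁻¹ min⁻¹)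
    Vy → G + J (4.050 min⁻¹)
    J + E ⇌ JE', settled at all times (6.540 M⁻¹)

- The flask gives a power of 0.68; the south-east run comes out alike, and the south-west run reaches 16.9%. At two percent of the west E turned, the west run makes G at 0.025 M min⁻¹ and the north run at 0.015 M min⁻¹. Raising the north fraction 0.520 of J to my 0.711 gives a north-over-west rate ratio of 0.628, and the ratio stored for the north run against the west run, at that same amount of G made, is 0.61.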